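The coupling partner is the limiting reagent in west, north-east, north and east. Each proposed cycle turns one partner and one substrate into one product, so equal charges mean a ceiling of full conversion, and that is the zero of the scale. With 1.20 M of partner against 2.0 M of substrate, product cannot pass 60.0% of the substrate charged.

common to all: free catalyst 2.8 mM

| run | substrate | coupling partner | temperature | remark | time |
|---|---|---|---|---|---|
| Friday's | 1 M | 1.2 M | 130 °C | run made earlier |  |
| west | 2.0 M | 1.20 M | 130 °C |  | 1.5 h |
| north-east | 2.0 M | 1.20 M | 70 °C |  | 1.5 h |
| north | 2.0 M | 1.20 M | 100 °C |  | 1.5 h |
| east | 2.0 M | 1.20 M | 40 °C |  | 1.5 h |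

Friday's run (percent of the substrate charged)

| time / min | product / % | substrate / % |
|---|---|---|
| 5.00 | 6.3 | 92.6 |
| 10.0 | 14.1 | 86.4 |
| 15.0 | 20.1 | 78.5 |
| 20.0 | 26.5 | 72.7 |
| 25.0 | 35.1 | 65.3 |

(scatter of a reading: 1 percentage point)

- the numbers in the tables scatter with a standard deviation of 1 percentage point
- steps that have been proposed: coupling partner + free catalyst -> catalyst intermediate A; substrate + catalyst intermediate A <-> catalyst intermediate B; catalyst intermediate B -> catalyst intermediate C; catalyst intermediate C -> free catalyst + product
- the earlier runs do not show what temperature does; that part of a forecast is a guess

- the flask that comes out highest in amount of product, in percent of the substrate charged, or "all alike" when all lie within 1.5 percentage points (west / north-east / north / east / all alike)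
- product at the end, in percent of the substrate charged, west
- product at the end, in percent of the substrate charged, north-east
- product at the end, in percent of the substrate charged, north
- product at the end, in percent of the substrate charged, east

Friday's product climbs in roughly equal steps to 35.1% at 25.0 min, so it is taken as zero order, with a molar rate of 14.0 mM/min. Per catalyst charged, this is the turnover frequency, the cycles each catalyst completes per minute, 5.01 /min. West needs 429 cycles per catalyst to use up its partner, and at 130 °C the frequency allows 451 in 1.5 h. On a flat rate the partner in west would last 85.5 min, shorter than the 1.5 h, and west would reach the ceiling.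

The weak link is the flat rate. By its last product reading, Friday's [coupling partner] stood near 0.849 M, while west's has to go towards zero to reach the ceiling. The surplus of cycles is a mere 5.30%, so a mean slowing of that size leaves west under the ceiling, and the reckoning commits to just below 60.0%.

The forecast gives west as highest, at 57% (50% to 60%), and reads Friday's run thus: “the catalyst is saturated and a step after substrate binding limits the rate”. Its temperature guess gives north 10%, north-east 1.5% and east 0.1%.

The flasks give west 57.4%, north 11.7%, north-east 1.01% and east 0.0238%, so west is highest.

    coupling partner + free catalyst → catalyst intermediate A (k = 512 /M/h, Ea = 61.0 kJ/mol)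
    substrate + catalyst intermediate A ⇌ catalyst intermediate B (K = 0.599 /M, k = 219 /M/h, Ea = 57.0 kJ/mol, ΔH = 14.0 kJ/mol)
    catalyst intermediate B → catalyst intermediate C (k = 855 /h, Ea = 94.0 kJ/mol)
    catalyst intermediate C → free catalyst + product (k = 87.7 /h, Ea = 90.0 kJ/mol)
    (constants at 100 °C)

West's product amounts to 410 cycles per catalyst, fewer than the 429 its partner allows, and 4.3% of the partner is left. The neighbouring flask is east read at 50 min, still at 40 °C. Friday's frequency, read at 130 °C, would give 250 cycles in that time, but east's 0.00817% of product amounts to 0.0584 cycles per catalyst. At that reading the catalyst in east stands as catalyst intermediate A 39.9%, catalyst intermediate B 18.7%, catalyst intermediate C 40.5% and free catalyst 0.904%.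

The data are calculated from invented constants, noise included.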